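The product stays dissolved up to 29 mM, so a short meeting was held on how much of it, crystals counted, stands in this flask at 15 h, and how far the solution then is from saturation.

starting material 0.050 M; free catalyst 3.6 mM; time 15 h

    starting material + free catalyst → catalyst intermediate A (k1 = 41 M⁻¹ h⁻¹)
    catalyst intermediate A ⇌ catalyst intermediate B (K2 = 0.51, k2 = 4.9 h⁻¹)
    catalyst intermediate B → free catalyst + product (k3 = 4.1 h⁻¹)
    crystals ⇌ product, rate k4*(cs4 - [product]) while solid is left; crystals form when [product] > cs4 (cs4 = 29 mM, k4 = 0.94 h⁻¹)

1. product and crystals together at 15 h, in percent of the starting material charged
2. concentration of product in solution at 15 h, in percent of saturation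

Minutes. I, who keep them, proposed to follow one catalyst round its cycle: free catalyst waits the inverse of 41 M⁻¹ h⁻¹ times [starting material], 0.488 h at the charge, and is then held in the intermediates for 0.926 h, the hold time, which does not depend on [starting material]. I said it adds up 0.204 h for the forward passage from intermediate A, 0.244 h for the last step, and 0.478 h for the fallbacks from intermediate B.

A colleague objected that the wait lengthens as [starting material] falls. I answered with a mean [starting material], guessed at 37.5 mM, which gives a cycle of 1.58 h and 34.3 mM consumed. That corrects the mean to 32.9 mM, the cycle to 1.67 h, and the amount consumed to 32.4 mM.

She added that catalyst still held in the intermediates at the end carries material that is not yet product. With 17.6 mM left the cycle is 2.31 h, so 1.44 mM is held, and I committed to 30.9 mM, or 61.9 %. That is more than saturation by 1.93 mM, which by my estimate builds up over the last 1.24 h at 1.56 mM h⁻¹. She took crystal growth to follow the same coefficient, which leaves an excess of 1.14 mM and a solution at 104 %.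

The forecast gave 61 % and 103.4 %, each a little lower than mine, with the solubility passed “only in the last hour or so”.

The simulation gives 61.7 % and 104 %.

At 15.0 h this flask has 35.4 % of its starting material left, which makes the wait 1.38 h, longer than the hold time of 0.926 h, a 59.8 % share of the cycle, and the flask has 58.8 % of its catalyst free, the resting state. In the neighbour flask charged with 0.0022 M of free catalyst, the same hold time, begun from this flask's mean of 32.9 mM, gives 19.8 mM consumed, a corrected mean [starting material] of 40.1 mM, a cycle of 1.53 h and 43.0 % of the charge consumed, and at 15.0 h that flask holds 57 % as starting material and 41.1 % as product.

Its constants are made up; the run is a simulation.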